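**Plan**
- The target has seven benzene rings (A to G in the order of the SMILES), six diaryl ether oxygens, seventeen OH groups and no stereocentre. All OH groups of rings B to G travel as methyl ethers until the last step.
- Ring A, numbered as 2-aryloxybenzene-1,3,5-triol, has its ether carbon C2 between the hydroxylated carbons C1 and C3. This is a malonate CH between its two ester carbonyl carbons, and C4–C5(OH)–C6 is the CH2–CO–CH2 unit of a 3-oxoglutarate. The retrosynthesis therefore cuts C3–C4 and C1–C6 (after two temporary ester groups on C4 and C6 are added), then the O–CH bond of the aryloxymalonate.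
- The hexamer phenol BCDEFG is cut at its five diaryl ether bonds. Each cut gives a phenol whose OH is flanked by two oxygen substituents (nucleophile) and an aryl halide (electrophile).
- Forward: ring B, a MOM-protected hindered phenol, is extended by rings C, D, E, F and G in turn. Each cycle is a copper-catalysed Ullmann coupling followed by hydrogenolysis of a benzyl ether that frees the next hindered phenol. MOM removal, O-alkylation with bromomalonate, closure of ring A, de-esterification and global demethylation follow.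
- Stereochemistry: none to set; the molecule is achiral.

Key step: step 17

Remark: on rings B, C, E, F and G, C1 is the carbon joined to the oxygen of the preceding ring and C4 the carbon para to it; on ring D, C1 bears the oxygen to ring C and C2 the oxygen to ring E. Compounds 1, 5, 9, 18, 21 and 23 are taken as purchasable.

**Route**

Step 1
Reactants: 1 4-hydroxy-2,6-dimethoxybenzaldehyde
Product: 2 2,6-dimethoxy-4-(methoxymethoxy)benzaldehyde
Conditions: NaH, DMF, 0 °C; then MOMCl, 0 °C to rt
Reagents that add atoms: chloromethyl methyl ether, COCCl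
Why: Williamson-type O-alkylation of the acidic para-formyl phenoxide with the reactive α-chloro ether should give the MOM ether, which later tolerates base, copper catalysis and hydrogenolysis.

Step 2
Reactants: 2 2,6-dimethoxy-4-(methoxymethoxy)benzaldehyde
Product: 4 2,6-dimethoxy-4-(methoxymethoxy)phenol, via aryl formate 3 (not isolated)
Conditions: mCPBA, CH2Cl2, 0 °C to rt; Na2S2O3 wash; then K2CO3 (cat.), MeOH, rt
Reagents that add atoms: meta-chloroperoxybenzoic acid, O=C(OO)c1cccc(Cl)c1
Why: In this Baeyer–Villiger (Dakin-type) oxidation the electron-rich 2,4,6-trioxygenated aryl group should migrate in preference to hydrogen, and methanolysis of the formate frees the phenol flanked by two methoxy groups with no regiochemical ambiguity.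

Step 3
Reactants: 5 4-bromo-2,6-dimethoxyphenol
Product: 6 2-(benzyloxy)-5-bromo-1,3-dimethoxybenzene
Conditions: BnBr, K2CO3, DMF, rt
Reagents that add atoms: benzyl bromide, BrCc1ccccc1
Why: Williamson ether synthesis masks the hindered phenol so that the building block for rings C, E and F acts only as an unhindered aryl bromide.

Step 4
Reactants: 4 2,6-dimethoxy-4-(methoxymethoxy)phenol; 6 2-(benzyloxy)-5-bromo-1,3-dimethoxybenzene
Product: 7 2-(benzyloxy)-5-[2,6-dimethoxy-4-(methoxymethoxy)phenoxy]-1,3-dimethoxybenzene (dimer BC benzyl ether)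
Conditions: CuI (10 mol%), picolinic acid (20 mol%), K3PO4, DMSO, 100 °C, Ar
Reagents that add atoms: none
Why: Ullmann diaryl ether coupling with a monovalent copper picolinate catalyst is suited to joining a doubly ortho-substituted phenoxide to an aryl bromide whose ortho positions are free, and MOM, benzyl and methyl ethers are inert to it.

Step 5
Reactants: 7 dimer BC benzyl ether
Product: 8 4-[2,6-dimethoxy-4-(methoxymethoxy)phenoxy]-2,6-dimethoxyphenol (dimer BC phenol)
Conditions: H2 (1 atm), 10% Pd/C, EtOAc, rt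
Reagents that add atoms: none
Why: Catalytic hydrogenolysis cleaves only the benzylic C–O bond and leaves the diaryl ether, the methyl ethers and the MOM acetal untouched.

Step 6
Reactants: 9 2,3,4-trimethoxyphenol
Product: 10 6-iodo-2,3,4-trimethoxyphenol
Conditions: I2, NaHCO3, THF–H2O, 0 °C to rt
Reagents that add atoms: iodine, II
Why: Electrophilic aromatic iodination of the phenoxide is directed ortho or para to oxygen, and since the para carbon carries methoxy the halogen should enter at C6, the only free ortho position.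

Step 7
Reactants: 10 6-iodo-2,3,4-trimethoxyphenol
Product: 11 2-(benzyloxy)-1-iodo-3,4,5-trimethoxybenzene
Conditions: BnBr, K2CO3, DMF, rt
Reagents that add atoms: benzyl bromide, BrCc1ccccc1
Why: Williamson ether synthesis gives the ring D building block, with the iodide at the future C1 and the masked hydroxyl at the future C2.

Step 8
Reactants: 8 dimer BC phenol; 11 2-(benzyloxy)-1-iodo-3,4,5-trimethoxybenzene
Product: 12 2-(benzyloxy)-1-{4-[2,6-dimethoxy-4-(methoxymethoxy)phenoxy]-3,5-dimethoxyphenoxy}-3,4,5-trimethoxybenzene (trimer BCD benzyl ether)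
Conditions: CuI (20 mol%), picolinic acid (40 mol%), K3PO4, DMSO, 110 °C, Ar
Reagents that add atoms: none
Why: This Ullmann diaryl ether coupling uses an aryl iodide so that its higher reactivity offsets the single ortho benzyloxy group of 11 and the two ortho methoxy groups of the phenol.

Step 9
Reactants: 12 trimer BCD benzyl ether
Product: 13 6-{4-[2,6-dimethoxy-4-(methoxymethoxy)phenoxy]-3,5-dimethoxyphenoxy}-2,3,4-trimethoxyphenol (trimer BCD phenol)
Conditions: H2 (1 atm), 10% Pd/C, EtOAc, rt
Reagents that add atoms: none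
Why: Hydrogenolysis of the benzyl ether frees the ring D hydroxyl at C2, between the aryloxy and methoxy substituents, without touching the other ethers.

Step 10
Reactants: 13 trimer BCD phenol; 6 2-(benzyloxy)-5-bromo-1,3-dimethoxybenzene
Product: 14 tetramer BCDE benzyl ether (13 O-arylated at the ring D hydroxyl with a 4-(benzyloxy)-3,5-dimethoxyphenyl group)
Conditions: CuI (20 mol%), picolinic acid (40 mol%), K3PO4, DMSO, 105 °C, Ar
Reagents that add atoms: none
Why: Ullmann diaryl ether coupling again pairs a phenoxide flanked by two oxygen substituents with the unhindered bromide 6, as in step 4.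

Step 11
Reactants: 14 tetramer BCDE benzyl ether
Product: 15 tetramer BCDE phenol (ring E is 4-hydroxy-3,5-dimethoxyphenyl)
Conditions: H2 (1 atm), 10% Pd/C, EtOAc, rt
Reagents that add atoms: none
Why: Benzyl ether hydrogenolysis frees the hindered ring E phenol under neutral conditions.

Step 12
Reactants: 15 tetramer BCDE phenol; 6 2-(benzyloxy)-5-bromo-1,3-dimethoxybenzene
Product: 16 pentamer BCDEF benzyl ether (15 O-arylated at the ring E hydroxyl with a 4-(benzyloxy)-3,5-dimethoxyphenyl group)
Conditions: CuI (20 mol%), picolinic acid (40 mol%), K3PO4, DMSO, 105 °C, Ar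
Reagents that add atoms: none
Why: Ullmann diaryl ether coupling of a 2,6-dimethoxyphenol-type phenoxide with the unhindered bromide 6 repeats the pairing of step 4.

Step 13
Reactants: 16 pentamer BCDEF benzyl ether
Product: 17 pentamer BCDEF phenol (ring F is 4-hydroxy-3,5-dimethoxyphenyl)
Conditions: H2 (1 atm), 10% Pd/C, EtOAc, rt
Reagents that add atoms: none
Why: Benzyl ether hydrogenolysis frees the hindered ring F phenol.

Step 14
Reactants: 17 pentamer BCDEF phenol; 18 5-bromo-1,2,3-trimethoxybenzene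
Product: 19 hexamer BCDEFG MOM ether (17 O-arylated at the ring F hydroxyl with a 3,4,5-trimethoxyphenyl group)
Conditions: CuI (20 mol%), picolinic acid (40 mol%), K3PO4, DMSO, 105 °C, Ar
Reagents that add atoms: none
Why: A final Ullmann diaryl ether coupling with the unhindered bromide 18 caps the chain with ring G.

Step 15
Reactants: 19 hexamer BCDEFG MOM ether
Product: 20 hexamer BCDEFG phenol (free OH at ring B C1, fourteen methyl ethers)
Conditions: HCl (conc., cat.), MeOH–THF, 50 °C
Reagents that add atoms: none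
Why: Acid-catalysed acetal exchange with methanol removes the MOM group, while aryl methyl ethers and diaryl ethers are stable to dilute acid.

Step 16
Reactants: 20 hexamer BCDEFG phenol; 21 diethyl bromomalonate
Product: 22 diethyl 2-(hexamer BCDEFG aryloxy)malonate
Conditions: K2CO3, acetone, reflux
Reagents that add atoms: none
Why: SN2 displacement of bromide from the bromomalonate by the phenoxide of ring B, which has no ortho substituents, is the standard route to aryloxymalonates and creates the future ring A ether carbon C2 at the sp3 stage.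

Step 17
Reactants: 22 diethyl 2-(hexamer BCDEFG aryloxy)malonate; 23 diethyl 3-oxopentanedioate
Product: 25 diethyl 2,4,6-trihydroxy-5-(hexamer BCDEFG aryloxy)benzene-1,3-dicarboxylate, via acyclic triester 24 (not isolated)
Conditions: NaOEt (3.5 equiv), 23 (3 equiv), EtOH–toluene, 80 to 115 °C with distillation of EtOH, Ar; then cold 1 M HCl
Reagents that add atoms: none
Why: Ethoxide turns 23 into its enolate, whose doubly activated methylene carbon attacks one ester carbonyl of 22 in an intermolecular Claisen condensation (loss of ethanol) to give the acyclic triester 24; the second activated methylene of 24 then attacks the remaining malonate ester carbonyl in a Dieckmann-type 6-exo-trig acyl substitution (second ethanol lost), and threefold enolisation gives the aromatic triol diester 25, so that the ring A bonds C3–C4 and C1–C6 are formed. The closest known reaction is the classical phloroglucinol synthesis, the sodium alkoxide condensation of diethyl malonate with diethyl 3-oxopentanedioate to diethyl 2,4,6-trihydroxybenzene-1,3-dicarboxylate; here the aryloxy group merely occupies the malonate carbon, which keeps one hydrogen for the final enolisation. No stereocentre is formed. The step needs C-acylation to win over O-acylation (which would lead to pyranones) and over self-condensation of 23: every Claisen step is reversible under ethoxide, the aromatic ring A as its stabilised polyanion is the thermodynamic sink, ethanol is distilled off and 23 is used in excess. Both partners are symmetric, so the ring can close in only one orientation, and because the ether carbon C2 was made in step 16 no substitution at an oxygen-flanked aromatic carbon is needed.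

Step 18
Reactants: 25 heptamer diester
Product: 27 2-(hexamer BCDEFG aryloxy)benzene-1,3,5-triol (heptamer tetradecamethyl ether), via dicarboxylic acid 26 (not isolated)
Conditions: KOH, H2O–EtOH (degassed), reflux, Ar; then HCl to pH 1, 70 °C
Reagents that add atoms: none
Why: Saponification followed by acidification gives a 2,4,6-trihydroxybenzene-1,3-dicarboxylic acid, which decarboxylates readily through its keto tautomers as in the classical phloroglucinol procedure, while methyl and diaryl ethers resist aqueous base and dilute acid.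

Step 19
Reactants: 27 heptamer tetradecamethyl ether
Product: 28 target heptamer (CNP0304148.0)
Conditions: BBr3 (40 equiv), CH2Cl2, −78 °C to rt; then H2O, 0 °C; work-up under Ar
Reagents that add atoms: none
Why: Lewis acid mediated aryl methyl ether cleavage with BBr3 proceeds by bromide attack at the methyl carbon of the boron-complexed ether, so all fourteen O–CH3 bonds should be cut while the six aryl–O–aryl bonds, which offer no sp3 carbon, remain.

**Compound list**

1 | 4-hydroxy-2,6-dimethoxybenzaldehyde | O=Cc1c(OC)cc(O)cc1OC | starting material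
2 | 2,6-dimethoxy-4-(methoxymethoxy)benzaldehyde | COCOc1cc(OC)c(C=O)c(OC)c1 | intermediate
3 | 2,6-dimethoxy-4-(methoxymethoxy)phenyl formate; not isolated | COCOc1cc(OC)c(OC=O)c(OC)c1 | intermediate
4 | 2,6-dimethoxy-4-(methoxymethoxy)phenol (ring B) | COCOc1cc(OC)c(O)c(OC)c1 | intermediate
5 | 4-bromo-2,6-dimethoxyphenol | COc1cc(Br)cc(OC)c1O | starting material
6 | 2-(benzyloxy)-5-bromo-1,3-dimethoxybenzene (building block for rings C, E, F) | COc1cc(Br)cc(OC)c1OCc1ccccc1 | intermediate
7 | 2-(benzyloxy)-5-[2,6-dimethoxy-4-(methoxymethoxy)phenoxy]-1,3-dimethoxybenzene (dimer BC benzyl ether) | COCOc1cc(OC)c(Oc2cc(OC)c(OCc3ccccc3)c(OC)c2)c(OC)c1 | intermediate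
8 | 4-[2,6-dimethoxy-4-(methoxymethoxy)phenoxy]-2,6-dimethoxyphenol (dimer BC phenol) | COCOc1cc(OC)c(Oc2cc(OC)c(O)c(OC)c2)c(OC)c1 | intermediate
9 | 2,3,4-trimethoxyphenol | COc1ccc(O)c(OC)c1OC | starting material
10 | 6-iodo-2,3,4-trimethoxyphenol | COc1cc(I)c(O)c(OC)c1OC | intermediate
11 | 2-(benzyloxy)-1-iodo-3,4,5-trimethoxybenzene (ring D building block) | COc1cc(I)c(OCc2ccccc2)c(OC)c1OC | intermediate
12 | trimer BCD benzyl ether: 2-(benzyloxy)-1-{4-[2,6-dimethoxy-4-(methoxymethoxy)phenoxy]-3,5-dimethoxyphenoxy}-3,4,5-trimethoxybenzene | COCOc1cc(OC)c(Oc2cc(OC)c(Oc3cc(OC)c(OC)c(OC)c3OCc3ccccc3)c(OC)c2)c(OC)c1 | intermediate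
13 | trimer BCD phenol: 6-{4-[2,6-dimethoxy-4-(methoxymethoxy)phenoxy]-3,5-dimethoxyphenoxy}-2,3,4-trimethoxyphenol | COCOc1cc(OC)c(Oc2cc(OC)c(Oc3cc(OC)c(OC)c(OC)c3O)c(OC)c2)c(OC)c1 | intermediate
14 | tetramer BCDE benzyl ether (ring E: 4-(benzyloxy)-3,5-dimethoxyphenyl on the ring D C2 oxygen) | COCOc1cc(OC)c(Oc2cc(OC)c(Oc3cc(OC)c(OC)c(OC)c3Oc3cc(OC)c(OCc4ccccc4)c(OC)c3)c(OC)c2)c(OC)c1 | intermediate
15 | tetramer BCDE phenol (ring E: 4-hydroxy-3,5-dimethoxyphenyl) | COCOc1cc(OC)c(Oc2cc(OC)c(Oc3cc(OC)c(OC)c(OC)c3Oc3cc(OC)c(O)c(OC)c3)c(OC)c2)c(OC)c1 | intermediate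
16 | pentamer BCDEF benzyl ether (ring F: 4-(benzyloxy)-3,5-dimethoxyphenyl on the ring E C4 oxygen) | COCOc1cc(OC)c(Oc2cc(OC)c(Oc3cc(OC)c(OC)c(OC)c3Oc3cc(OC)c(Oc4cc(OC)c(OCc5ccccc5)c(OC)c4)c(OC)c3)c(OC)c2)c(OC)c1 | intermediate
17 | pentamer BCDEF phenol (ring F: 4-hydroxy-3,5-dimethoxyphenyl) | COCOc1cc(OC)c(Oc2cc(OC)c(Oc3cc(OC)c(OC)c(OC)c3Oc3cc(OC)c(Oc4cc(OC)c(O)c(OC)c4)c(OC)c3)c(OC)c2)c(OC)c1 | intermediate
18 | 5-bromo-1,2,3-trimethoxybenzene (ring G) | COc1cc(Br)cc(OC)c1OC | starting material
19 | hexamer BCDEFG MOM ether (ring G: 3,4,5-trimethoxyphenyl on the ring F C4 oxygen) | COCOc1cc(OC)c(Oc2cc(OC)c(Oc3cc(OC)c(OC)c(OC)c3Oc3cc(OC)c(Oc4cc(OC)c(Oc5cc(OC)c(OC)c(OC)c5)c(OC)c4)c(OC)c3)c(OC)c2)c(OC)c1 | intermediate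
20 | hexamer BCDEFG phenol (free OH at ring B C1, fourteen OMe) | Oc1cc(OC)c(Oc2cc(OC)c(Oc3cc(OC)c(OC)c(OC)c3Oc3cc(OC)c(Oc4cc(OC)c(Oc5cc(OC)c(OC)c(OC)c5)c(OC)c4)c(OC)c3)c(OC)c2)c(OC)c1 | intermediate
21 | diethyl bromomalonate | CCOC(=O)C(Br)C(=O)OCC | starting material
22 | diethyl 2-(hexamer BCDEFG aryloxy)malonate | CCOC(=O)C(Oc1cc(OC)c(Oc2cc(OC)c(Oc3cc(OC)c(OC)c(OC)c3Oc3cc(OC)c(Oc4cc(OC)c(Oc5cc(OC)c(OC)c(OC)c5)c(OC)c4)c(OC)c3)c(OC)c2)c(OC)c1)C(=O)OCC | intermediate
23 | diethyl 3-oxopentanedioate | CCOC(=O)CC(=O)CC(=O)OCC | starting material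
24 | acyclic mono-Claisen triester, diethyl 2-[2-(hexamer aryloxy)-3-ethoxy-3-oxopropanoyl]-3-oxopentanedioate; not isolated, epimerisable CH centres undefined | CCOC(=O)C(Oc1cc(OC)c(Oc2cc(OC)c(Oc3cc(OC)c(OC)c(OC)c3Oc3cc(OC)c(Oc4cc(OC)c(Oc5cc(OC)c(OC)c(OC)c5)c(OC)c4)c(OC)c3)c(OC)c2)c(OC)c1)C(=O)C(C(=O)OCC)C(=O)CC(=O)OCC | intermediate
25 | diethyl 2,4,6-trihydroxy-5-(hexamer BCDEFG aryloxy)benzene-1,3-dicarboxylate (heptamer diester) | CCOC(=O)c1c(O)c(Oc2cc(OC)c(Oc3cc(OC)c(Oc4cc(OC)c(OC)c(OC)c4Oc4cc(OC)c(Oc5cc(OC)c(Oc6cc(OC)c(OC)c(OC)c6)c(OC)c5)c(OC)c4)c(OC)c3)c(OC)c2)c(O)c(C(=O)OCC)c1O | intermediate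
26 | 2,4,6-trihydroxy-5-(hexamer BCDEFG aryloxy)benzene-1,3-dicarboxylic acid; not isolated | OC(=O)c1c(O)c(Oc2cc(OC)c(Oc3cc(OC)c(Oc4cc(OC)c(OC)c(OC)c4Oc4cc(OC)c(Oc5cc(OC)c(Oc6cc(OC)c(OC)c(OC)c6)c(OC)c5)c(OC)c4)c(OC)c3)c(OC)c2)c(O)c(C(=O)O)c1O | intermediate
27 | 2-(hexamer BCDEFG aryloxy)benzene-1,3,5-triol (heptamer tetradecamethyl ether) | Oc1cc(O)c(Oc2cc(OC)c(Oc3cc(OC)c(Oc4cc(OC)c(OC)c(OC)c4Oc4cc(OC)c(Oc5cc(OC)c(Oc6cc(OC)c(OC)c(OC)c6)c(OC)c5)c(OC)c4)c(OC)c3)c(OC)c2)c(O)c1 | intermediate
28 | CNP0304148.0, heptaphenyl hexaether with seventeen hydroxyl groups | Oc1cc(O)c(Oc2cc(O)c(Oc3cc(O)c(Oc4cc(O)c(O)c(O)c4Oc4cc(O)c(Oc5cc(O)c(Oc6cc(O)c(O)c(O)c6)c(O)c5)c(O)c4)c(O)c3)c(O)c2)c(O)c1 | target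

**Totals**

Total step count: 19. Longest linear sequence: 16 steps (steps 1, 2, 4, 5 and 8 to 19, from 1 to 28).

**Steps most likely to fail**

1. Step 17. The malonate may rest as its unreactive enolate while 23 condenses with itself, or O-acylation may divert the acyclic adduct to pyranones, so that ring A does not close. The fallback sets out from 20 and comes back to the route at 28. Phenol 20 would be arylated by nucleophilic aromatic substitution on 4-fluoro-3,5-dimethoxybenzaldehyde (K2CO3, DMSO, 120 °C), with the para-formyl group activating the fluoride, to give the heptamer aldehyde F1. Baeyer–Villiger oxidation (mCPBA, CH2Cl2) would give the heptamer aryl formate F2, and methanolysis (K2CO3, MeOH) the heptamer hexadecamethyl ether phenol F3, in which ring A already carries the 1,3,5-trioxygenated pattern with the ether at C2. BBr3 in CH2Cl2 would then cleave sixteen methyl ethers to give 28.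

2. Step 8. Coupling at the ortho-substituted, electron-rich iodide may be slower than reduction of the iodide and oxidation of the doubly flanked phenoxide, so little diaryl ether forms. The fallback sets out from 8 (ring D taken from 18) and comes back at 13. Rieche formylation of 18 (Cl2CHOMe, TiCl4, CH2Cl2, 0 °C) would give 6-bromo-2,3,4-trimethoxybenzaldehyde F4, in which the ortho-formyl group activates the bromide. Displacement by the phenoxide of 8 (K2CO3, CuI cat., DMF, 120 °C) would give the trimer BCD aldehyde F5. Baeyer–Villiger oxidation (mCPBA, CH2Cl2) would give the trimer BCD formate F6, and methanolysis (K2CO3, MeOH) the phenol 13. The formyl group thus serves first as activator and then as the latent ring D hydroxyl.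

3. Step 19. Cleavage of the fourteen methyl ethers may stop short, and the free polyphenol may oxidise in air during aqueous work-up and chromatography. The fallback sets out from 27 and comes back at 28. The crude product of the BBr3 treatment would be acetylated directly (Ac2O, pyridine, rt) to the heptamer heptadecaacetate F7, which is stable and can be purified on silica; partly methylated acetates would be separated and returned to BBr3. Acid-catalysed methanolysis of F7 (AcCl cat., MeOH, Ar, rt) would then release 28 under non-basic, oxygen-free conditions.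

**Further compounds**

F1 | step 17 | 4-(hexamer BCDEFG aryloxy)-3,5-dimethoxybenzaldehyde | O=Cc1cc(OC)c(Oc2cc(OC)c(Oc3cc(OC)c(Oc4cc(OC)c(OC)c(OC)c4Oc4cc(OC)c(Oc5cc(OC)c(Oc6cc(OC)c(OC)c(OC)c6)c(OC)c5)c(OC)c4)c(OC)c3)c(OC)c2)c(OC)c1
F2 | step 17 | 4-(hexamer BCDEFG aryloxy)-3,5-dimethoxyphenyl formate | O=COc1cc(OC)c(Oc2cc(OC)c(Oc3cc(OC)c(Oc4cc(OC)c(OC)c(OC)c4Oc4cc(OC)c(Oc5cc(OC)c(Oc6cc(OC)c(OC)c(OC)c6)c(OC)c5)c(OC)c4)c(OC)c3)c(OC)c2)c(OC)c1
F3 | step 17 | 4-(hexamer BCDEFG aryloxy)-3,5-dimethoxyphenol (heptamer hexadecamethyl ether) | Oc1cc(OC)c(Oc2cc(OC)c(Oc3cc(OC)c(Oc4cc(OC)c(OC)c(OC)c4Oc4cc(OC)c(Oc5cc(OC)c(Oc6cc(OC)c(OC)c(OC)c6)c(OC)c5)c(OC)c4)c(OC)c3)c(OC)c2)c(OC)c1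
F4 | step 8 | 6-bromo-2,3,4-trimethoxybenzaldehyde | COc1cc(Br)c(C=O)c(OC)c1OC
F5 | step 8 | 6-{4-[2,6-dimethoxy-4-(methoxymethoxy)phenoxy]-3,5-dimethoxyphenoxy}-2,3,4-trimethoxybenzaldehyde | COCOc1cc(OC)c(Oc2cc(OC)c(Oc3cc(OC)c(OC)c(OC)c3C=O)c(OC)c2)c(OC)c1
F6 | step 8 | 6-{4-[2,6-dimethoxy-4-(methoxymethoxy)phenoxy]-3,5-dimethoxyphenoxy}-2,3,4-trimethoxyphenyl formate | COCOc1cc(OC)c(Oc2cc(OC)c(Oc3cc(OC)c(OC)c(OC)c3OC=O)c(OC)c2)c(OC)c1
F7 | step 19 | heptadecaacetate of the target | CC(=O)Oc1cc(OC(C)=O)c(Oc2cc(OC(C)=O)c(Oc3cc(OC(C)=O)c(Oc4cc(OC(C)=O)c(OC(C)=O)c(OC(C)=O)c4Oc4cc(OC(C)=O)c(Oc5cc(OC(C)=O)c(Oc6cc(OC(C)=O)c(OC(C)=O)c(OC(C)=O)c6)c(OC(C)=O)c5)c(OC(C)=O)c4)c(OC(C)=O)c3)c(OC(C)=O)c2)c(OC(C)=O)c1
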